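The number 0.766 is what I carry through this flask: the reach of a charge of D, meaning the natural logarithm of G charged over G left once G has stopped falling, read from the mean of Friday's readings from 40.0 h on.

the same everywhere: G 0.10 M; D 0.50 mM; temperature 110 °C
- Friday's: the very flask that is asked about, followed so far
- flask: time 6.0 d

- Friday's (time / h: E / %, G / %): 12.0: 34.2, 61.2; 40.0: 43.5, 46.9; 72.0: 44.1, 47.1; 96.0: 44.0, 45.7; 144: 42.4, 46.2

(each reading ± 1 percentage point)

- east: at 6.0 d take out 90% of the E then present, then wait 12 d
- north-east: at 6.0 d raise the temperature by 10 K, then wait 12 d
- north: at 6.0 d add D, 100% of the amount charged, then wait 12 d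
- west: change nothing and wait 12 d more

- E taken out counts as made
- additions bring no volume worth counting
- the earlier runs do not show what temperature does; that part of a forecast is a guess

1. E, in percent of the G first charged, at 6.0 d
2. what to do for the largest gain in E; "none" if nothing gains more than 2 percentage points (east / north-east / north / west / none)
3. E present, with what was taken out counted in, in percent of the G first charged, after north-east
4. E present, with what was taken out counted in, in percent of the G first charged, after north

Has Friday's flask stopped? Yes, as far as the readings show: from 40.0 h on, G stays near 46.5% and E moves within the scatter.

Why has it stopped? The readings of G and E cannot separate an equilibrium from a dying catalyst. E plus G also stops falling, though, so I assume that D dies. If D dies first-order, G falls pseudo-first-order with a rate proportional to the active D, and integrating gives a logarithmic drop proportional to the D charged. On that assumption a second charge doubles the reach, and east, north-east and west give nothing.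

How much of that new drop becomes E? I use the reach s as a clock, so G = exp(−s) and dE/ds = G − rE, where r is the selectivity factor, the rate constant for loss of E over that for loss of G. Trying r = 0.5 gives E = 2(√G − G), which is 43.4% at Friday's G, in line with the readings. After north I reckon G at 21.6% and E at 49.8%, a gain of 6.4 percentage points against the margin of 2 points, so I choose north.

The forecast gives 43.5% (42.3% to 44.7%) now, north as best, 42% (36% to 49%) after north-east and 62% (42% to 68%) after north. It reasons “Fresh D should give about the same ln G drop”, as I do, but it takes a selectivity of about 80% for that drop, so we part on the E after north.

The flask gives 44.3% now and 44.3% after north-east. The best choice is north, which gains 6.7 points and reaches 51.1%, 11 points under the forecast.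

    G + D ⇌ J (K = 1.70 /M, k = 1000 /M/h, Ea = 84.0 kJ/mol, ΔH = −5.00 kJ/mol)
    J → D + E (k = 100 /h, Ea = 93.0 kJ/mol)
    D + E → D + L (k = 68.0 /M/h, Ea = 60.0 kJ/mol)
    D → X (k = 0.0930 /h, Ea = 112 kJ/mol)
    (constants at 110 °C)

In this flask E is made 6.22 times faster than it is used up, each step taken net, at 6.26 h, yet its half-life by the turning into L is then 38 h, shorter than 6.0 d, and after north the doubled reach of 1.53 gave me 49.8% of E where the flask stands at 51.1%. For the neighbour flask charged with 0.0013 M of D, the reach scales to 1.99, which gives G 13.6% and E 46.6%, and that flask holds G 13.1% and E 48.0% at 144 h.

The data were generated by integration on assumed constants.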